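## Retrosynthetic overview

1. Target 21 ⇐ dibenzyl ether 20 (hydrogenolysis) ⇐ α-aryloxy ketone 19 (chelation-controlled reduction sets the carbinol centre).
2. 19 ⇐ late Mitsunobu C–O coupling, with inversion, of aryltetralin phenol 13 (C27) and lactate-derived (S)-α-hydroxy ketone 18 (C17).
3. 13 ⇐ Friedel–Crafts closure of the tetralin ring (C1–C8a bond) from carbinol 11 ⇐ aldehyde 10 + aryl Grignard from 5.
4. 10 ⇐ Negishi coupling of iodo ester 8 with aryl bromide 4; 8 ⇐ (S)-β-methyl-γ-butyrolactone 6 by trans-methylation and iodide ring opening.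
5. All three guaiacyl rings ⇐ catechol via 4-bromo-2-methoxyphenol 3; 18 ⇐ ethyl (S)-lactate + 4. The only ring formed is the tetralin carbocycle (step 10); the aromatic rings are bought.

Assumption: (S)-4-methyloxolan-2-one (6) is bought as the single enantiomer. Reagents and protecting-group reagents are given with SMILES in each step and are not numbered.

## Route

**Step 1**
Reactants: 1, catechol
Product: 2, guaiacol (2-methoxyphenol)
Conditions: MeI (1.0 equiv), K2CO3, acetone, reflux; base extraction/distillation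
Reagents that add atoms: iodomethane, CI
Why: Williamson mono-O-methylation of a symmetrical diphenol; veratrole and unreacted catechol are removed by extraction and distillation.

**Step 2**
Reactants: 2, guaiacol
Product: 3, 4-bromo-2-methoxyphenol
Conditions: NBS, MeCN, 0 °C → rt
Reagents that add atoms: N-bromosuccinimide, BrN1C(=O)CCC1=O
Why: Electrophilic aromatic bromination; the free OH is the stronger director, so bromine enters para to it.

**Step 3**
Reactants: 3, 4-bromo-2-methoxyphenol
Product: 4, 1-(benzyloxy)-4-bromo-2-methoxybenzene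
Conditions: BnBr, K2CO3, DMF, rt
Reagents that add atoms: benzyl bromide, BrCc1ccccc1
Why: Williamson benzylation gives the phenol protection that is carried to the last step.

**Step 4**
Reactants: 3, 4-bromo-2-methoxyphenol
Product: 5, (4-bromo-2-methoxyphenoxy)(tert-butyl)dimethylsilane
Conditions: TBSCl, imidazole, DMF, rt
Reagents that add atoms: tert-butyldimethylsilyl chloride, CC(C)(C)[Si](C)(C)Cl
Why: Phenol silylation gives a protecting group removable by fluoride in the presence of benzyl ethers.

**Step 5**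
Reactants: 6, (S)-4-methyloxolan-2-one
Product: 7, (3S,4S)-3,4-dimethyloxolan-2-one (trans)
Conditions: LDA, THF, −78 °C; MeI, −78 → −40 °C
Reagents that add atoms: iodomethane, CI
Why: Lactone enolate alkylation; MeI approaches anti to the adjacent C4 methyl, setting C3 as S (trans, expected about 10:1, minor cis isomer removed by chromatography).

**Step 6**
Reactants: 7, (3S,4S)-3,4-dimethyloxolan-2-one
Product: 8, ethyl (2S,3S)-4-iodo-2,3-dimethylbutanoate
Conditions: TMSI (2 equiv), EtOH (3 equiv), CH2Cl2, 0 °C → reflux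
Reagents that add atoms: iodotrimethylsilane, C[Si](C)(C)I; ethanol, CCO
Why: Silyl-activated SN2 opening of the lactone by iodide at the O–CH2 carbon with in situ esterification; no bond to a stereocentre is broken.

**Step 7**
Reactants: 8, ethyl (2S,3S)-4-iodo-2,3-dimethylbutanoate; 4, 1-(benzyloxy)-4-bromo-2-methoxybenzene
Product: 9, ethyl (2S,3R)-4-[4-(benzyloxy)-3-methoxyphenyl]-2,3-dimethylbutanoate
Conditions: 8, Zn dust (TMSCl/BrCH2CH2Br-activated), DMA, 40 °C; then 4, Pd(OAc)2 (3 mol %), SPhos (6 mol %), THF, rt → 50 °C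
Reagents that add atoms: none
Why: Negishi sp3–sp2 cross-coupling of an ester-tolerant primary alkylzinc iodide; both stereocentres are remote from zinc and unchanged (the 3S → 3R change is a CIP priority change only).

**Step 8**
Reactants: 9, ethyl (2S,3R)-4-[4-(benzyloxy)-3-methoxyphenyl]-2,3-dimethylbutanoate
Product: 10, (2S,3R)-4-[4-(benzyloxy)-3-methoxyphenyl]-2,3-dimethylbutanal
Conditions: DIBAL-H (1.1 equiv), CH2Cl2, −78 °C; MeOH, Rochelle salt; used crude
Reagents that add atoms: none
Why: Partial ester reduction through the aluminium hemiacetal, which is stable at −78 °C; the cold, non-basic work-up and immediate use avoid α-epimerisation.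

**Step 9**
Reactants: 10, (2S,3R)-4-[4-(benzyloxy)-3-methoxyphenyl]-2,3-dimethylbutanal; 5, (4-bromo-2-methoxyphenoxy)(tert-butyl)dimethylsilane
Product: 11, (2S,3R)-4-[4-(benzyloxy)-3-methoxyphenyl]-1-{4-[(tert-butyldimethylsilyl)oxy]-3-methoxyphenyl}-2,3-dimethylbutan-1-ol (mixture of C1 epimers)
Conditions: 5, Mg, THF (I2 cat.); then 10, THF, −78 → 0 °C
Reagents that add atoms: none
Why: Grignard 1,2-addition to the aldehyde; the carbinol configuration is irrelevant because the centre is ionised in the next step.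

**Step 10**
Reactants: 11, the carbinol mixture
Product: 12, tert-butyl{4-[(1S,2S,3R)-7-(benzyloxy)-6-methoxy-2,3-dimethyl-1,2,3,4-tetrahydronaphthalen-1-yl]-2-methoxyphenoxy}dimethylsilane
Conditions: TFA (5 equiv), CH2Cl2, −20 → 0 °C
Reagents that add atoms: none
Why: Intramolecular Friedel–Crafts alkylation; the p-siloxybenzyl cation is trapped para to OMe through a chair-like transition state with aryl and both methyls pseudo-equatorial, setting C1 as S (aryl trans to the C2 methyl).

**Step 11**
Reactants: 12, the silyl-protected aryltetralin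
Product: 13, 4-[(1S,2S,3R)-7-(benzyloxy)-6-methoxy-2,3-dimethyl-1,2,3,4-tetrahydronaphthalen-1-yl]-2-methoxyphenol
Conditions: TBAF, THF, 0 °C
Reagents that add atoms: none
Why: Fluoride desilylation frees only the pendant phenol; the benzyl ether is untouched.

**Step 12**
Reactants: 14, ethyl (S)-lactate
Product: 15, ethyl (S)-2-[(tert-butyldimethylsilyl)oxy]propanoate
Conditions: TBSCl, imidazole, DMF, 0 °C → rt
Reagents that add atoms: tert-butyldimethylsilyl chloride, CC(C)(C)[Si](C)(C)Cl
Why: Silyl protection of the secondary alcohol without touching the stereocentre.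

**Step 13**
Reactants: 15, ethyl (S)-2-[(tert-butyldimethylsilyl)oxy]propanoate
Product: 16, (S)-2-[(tert-butyldimethylsilyl)oxy]-N-methoxy-N-methylpropanamide
Conditions: MeNHOMe·HCl, i-PrMgCl, THF, −20 → 0 °C
Reagents that add atoms: N,O-dimethylhydroxylamine hydrochloride, CNOC.Cl
Why: Weinreb amide formation by ester aminolysis with the magnesium amide, which does not enolise the α-silyloxy ester.

**Step 14**
Reactants: 16, the Weinreb amide; 4, 1-(benzyloxy)-4-bromo-2-methoxybenzene
Product: 17, (S)-1-[4-(benzyloxy)-3-methoxyphenyl]-2-[(tert-butyldimethylsilyl)oxy]propan-1-one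
Conditions: 4, Mg, THF; then 16, THF, 0 °C → rt; aq. NH4Cl
Reagents that add atoms: none
Why: Weinreb ketone synthesis; the chelated tetrahedral intermediate stops the addition at the ketone and the α-centre is retained.

**Step 15**
Reactants: 17, the α-silyloxy ketone
Product: 18, (S)-1-[4-(benzyloxy)-3-methoxyphenyl]-2-hydroxypropan-1-one
Conditions: HF·pyridine, THF, 0 °C → rt
Reagents that add atoms: none
Why: Mildly acidic fluoride desilylation avoids the base-mediated enolisation that would racemise the α-hydroxy ketone.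

**Step 16**
Reactants: 13, the aryltetralin phenol; 18, the (S)-α-hydroxy ketone
Product: 19, (2R)-1-[4-(benzyloxy)-3-methoxyphenyl]-2-{4-[(1S,2S,3R)-7-(benzyloxy)-6-methoxy-2,3-dimethyl-1,2,3,4-tetrahydronaphthalen-1-yl]-2-methoxyphenoxy}propan-1-one
Conditions: PPh3, DIAD (added last), THF, 0 °C → rt
Reagents that add atoms: none
Why: Mitsunobu etherification; the phenol displaces the carbonyl-activated oxyphosphonium by SN2 with inversion, converting the (S)-carbinol into the (R)-aryl ether centre of the target.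

**Step 17**
Reactants: 19, the α-aryloxy ketone
Product: 20, (1S,2R)-1-[4-(benzyloxy)-3-methoxyphenyl]-2-{4-[(1S,2S,3R)-7-(benzyloxy)-6-methoxy-2,3-dimethyl-1,2,3,4-tetrahydronaphthalen-1-yl]-2-methoxyphenoxy}propan-1-ol (erythro)
Conditions: Zn(BH4)2, Et2O, −20 → 0 °C; minor threo isomer removed by chromatography
Reagents that add atoms: none
Why: Chelation-controlled (Cram chelate) reduction; zinc bridges the carbonyl and α-aryloxy oxygens and hydride adds from the face of the α-hydrogen, giving the anti (erythro) 1S alcohol.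

**Step 18**
Reactants: 20, the dibenzyl ether
Product: 21, (1S,2R)-1-(4-hydroxy-3-methoxyphenyl)-2-{4-[(1S,2S,3R)-7-hydroxy-6-methoxy-2,3-dimethyl-1,2,3,4-tetrahydronaphthalen-1-yl]-2-methoxyphenoxy}propan-1-ol (CID 53359464)
Conditions: H2 (1 atm), 10% Pd/C, EtOAc, rt; stopped after 2 equiv H2
Reagents that add atoms: none
Why: Hydrogenolysis of the two aryl benzyl ethers, which is much faster in neutral EtOAc than cleavage of the secondary benzylic alcohol.

## Compound list

1 | catechol | Oc1ccccc1O | starting material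
2 | guaiacol | COc1ccccc1O | intermediate
3 | 4-bromo-2-methoxyphenol | COc1cc(Br)ccc1O | intermediate
4 | 1-(benzyloxy)-4-bromo-2-methoxybenzene | COc1cc(Br)ccc1OCc1ccccc1 | intermediate
5 | (4-bromo-2-methoxyphenoxy)(tert-butyl)dimethylsilane | COc1cc(Br)ccc1O[Si](C)(C)C(C)(C)C | intermediate
6 | (S)-4-methyloxolan-2-one | C[C@@H]1COC(=O)C1 | starting material
7 | (3S,4S)-3,4-dimethyloxolan-2-one | C[C@@H]1COC(=O)[C@H]1C | intermediate
8 | ethyl (2S,3S)-4-iodo-2,3-dimethylbutanoate | CCOC(=O)[C@@H](C)[C@H](C)CI | intermediate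
9 | ethyl (2S,3R)-4-[4-(benzyloxy)-3-methoxyphenyl]-2,3-dimethylbutanoate | CCOC(=O)[C@@H](C)[C@H](C)Cc1ccc(OCc2ccccc2)c(OC)c1 | intermediate
10 | (2S,3R)-4-[4-(benzyloxy)-3-methoxyphenyl]-2,3-dimethylbutanal | O=C[C@@H](C)[C@H](C)Cc1ccc(OCc2ccccc2)c(OC)c1 | intermediate
11 | (2S,3R)-4-[4-(benzyloxy)-3-methoxyphenyl]-1-{4-[(tert-butyldimethylsilyl)oxy]-3-methoxyphenyl}-2,3-dimethylbutan-1-ol, C1 epimers | COc1cc(C(O)[C@@H](C)[C@H](C)Cc2ccc(OCc3ccccc3)c(OC)c2)ccc1O[Si](C)(C)C(C)(C)C | intermediate
12 | tert-butyl{4-[(1S,2S,3R)-7-(benzyloxy)-6-methoxy-2,3-dimethyl-1,2,3,4-tetrahydronaphthalen-1-yl]-2-methoxyphenoxy}dimethylsilane | COc1cc([C@H]2c3cc(OCc4ccccc4)c(OC)cc3C[C@@H](C)[C@@H]2C)ccc1O[Si](C)(C)C(C)(C)C | intermediate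
13 | 4-[(1S,2S,3R)-7-(benzyloxy)-6-methoxy-2,3-dimethyl-1,2,3,4-tetrahydronaphthalen-1-yl]-2-methoxyphenol | COc1cc([C@H]2c3cc(OCc4ccccc4)c(OC)cc3C[C@@H](C)[C@@H]2C)ccc1O | intermediate
14 | ethyl (S)-lactate | CCOC(=O)[C@H](C)O | starting material
15 | ethyl (S)-2-[(tert-butyldimethylsilyl)oxy]propanoate | CCOC(=O)[C@H](C)O[Si](C)(C)C(C)(C)C | intermediate
16 | (S)-2-[(tert-butyldimethylsilyl)oxy]-N-methoxy-N-methylpropanamide | CON(C)C(=O)[C@H](C)O[Si](C)(C)C(C)(C)C | intermediate
17 | (S)-1-[4-(benzyloxy)-3-methoxyphenyl]-2-[(tert-butyldimethylsilyl)oxy]propan-1-one | COc1cc(C(=O)[C@H](C)O[Si](C)(C)C(C)(C)C)ccc1OCc1ccccc1 | intermediate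
18 | (S)-1-[4-(benzyloxy)-3-methoxyphenyl]-2-hydroxypropan-1-one | COc1cc(C(=O)[C@H](C)O)ccc1OCc1ccccc1 | intermediate
19 | (2R)-1-[4-(benzyloxy)-3-methoxyphenyl]-2-{4-[(1S,2S,3R)-7-(benzyloxy)-6-methoxy-2,3-dimethyl-1,2,3,4-tetrahydronaphthalen-1-yl]-2-methoxyphenoxy}propan-1-one | COc1cc(C(=O)[C@@H](C)Oc2ccc([C@H]3c4cc(OCc5ccccc5)c(OC)cc4C[C@@H](C)[C@@H]3C)cc2OC)ccc1OCc1ccccc1 | intermediate
20 | (1S,2R)-1-[4-(benzyloxy)-3-methoxyphenyl]-2-{4-[(1S,2S,3R)-7-(benzyloxy)-6-methoxy-2,3-dimethyl-1,2,3,4-tetrahydronaphthalen-1-yl]-2-methoxyphenoxy}propan-1-ol | COc1cc([C@H](O)[C@@H](C)Oc2ccc([C@H]3c4cc(OCc5ccccc5)c(OC)cc4C[C@@H](C)[C@@H]3C)cc2OC)ccc1OCc1ccccc1 | intermediate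
21 | (1S,2R)-1-(4-hydroxy-3-methoxyphenyl)-2-{4-[(1S,2S,3R)-7-hydroxy-6-methoxy-2,3-dimethyl-1,2,3,4-tetrahydronaphthalen-1-yl]-2-methoxyphenoxy}propan-1-ol | COc1cc([C@H](O)[C@@H](C)Oc2ccc([C@H]3c4cc(O)c(OC)cc4C[C@@H](C)[C@@H]3C)cc2OC)ccc1O | target

## Summary

Total steps: 18.

Longest linear sequence: 11 steps (1 → 2 → 3 → 4 → 9 → 10 → 11 → 12 → 13 → 19 → 20 → 21; steps 1, 2, 3, 7, 8, 9, 10, 11, 16, 17, 18).

Steps most likely to fail:

1. **Step 16 (Mitsunobu of a hindered o-methoxyphenol with an α-hydroxy ketone).** Risks are low conversion, elimination, or erosion of configuration at the α-carbon. Fallback: form the C–O bond on a lactate ester instead. Mitsunobu of 13 with ethyl (S)-lactate (14), conversion of the resulting (R)-aryloxypropanoate to its Weinreb amide, then addition of the Grignard from 4 gives 19.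

2. **Step 10 (Friedel–Crafts cyclisation).** Risks are E1 loss of a proton to the styrene and re-protonation, which would scramble C2, and some closure at the position between CH2 and OMe. Fallback: change the electrophile. Desilylate 11 first and cyclise the free p-hydroxybenzyl alcohol through its neutral p-quinone methide (catalytic mild Lewis acid), which closes the same bond without a free benzylic cation.

3. **Step 6 (iodide opening of the β-branched lactone).** Risks are slow SN2 at the hindered CH2 and relactonisation of the iodo ester. Fallback: reduce 7 with LiAlH4 to the C2-symmetric (2S,3S)-2,3-dimethylbutane-1,4-diol, monosilylate (both hydroxyls are equivalent), convert the other hydroxyl to the iodide (Appel), run the same Negishi coupling with 4, then desilylate and oxidise to 10.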